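(The data were computed from invented constants; noise was put on by code.)

At 6.0 min a flask at 70 °C should be long finished: amber reads 18.7 % at 50.0 s and 18.9 % at 80.0 s. So the question is what share of the substrate ends as target, and two chemists argue it at the blackboard.

| setting | grey | amber | beta | alpha | eta | gamma |
|---|---|---|---|---|---|---|
| substrate | 0.30 M | 0.30 M | 1.2 M | 0.30 M | 0.30 M | 1.2 M |
| first nucleophile | 1.2 equiv | 1.2 equiv | 1.20 equiv | 1.20 equiv | 1.20 equiv | 1.20 equiv |
| second nucleophile | 0.67 equiv | 2 equiv | 1.00 equiv | 1.00 equiv | 1.00 equiv | 1.00 equiv |
| temperature | 70 °C | 70 °C | 70 °C | 70 °C | 50 °C | 50 °C |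
| remark | run made earlier | run made earlier |  |  |  |  |
| time |  |  | 6.0 min | 6.0 min | 6.0 min | 6.0 min |

| grey: time / s | grey: target / % | amber: time / s | amber: target / % |
|---|---|---|---|
| 10.0 | 11.5 | 20.0 | 15.6 |
| 12.0 | 13.3 | 40.0 | 18.3 |
| 30.0 | 18.6 | 50.0 | 18.7 |
| 80.0 | 21.5 | 80.0 | 18.9 |

(scatter of a reading: 0.5 percentage points)
1. all flasks from highest to lowest amount of target, in percent of the substrate charged, at 6.0 min (beta / alpha / eta / gamma)
2. the same order at 40 s (beta / alpha / eta / gamma)
3. the amount of target, in percent of the substrate charged of the flask you put first, at 6.0 min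
4. the amount of target, in percent of the substrate charged of the flask you put last, at 6.0 min

Tom's view is a capture contest. Substrate falls at first order to something that first nucleophile (concentration B) captures as target, against a loss K and the second nucleophile (concentration D, weight c). The target share is then B/(B + K + cD). The grey and amber plateaus give K and c, and for beta that makes 43.2 %.

Vera looks at the grey curve instead. Its gap to the last reading closes at 0.0765 s⁻¹ over the first reading, but at 0.0577 s⁻¹ later, so it closes faster early. These are readings with scatter, but she takes the excess as substrate lost in pairs. Her number is Λ, the start rate of pairwise loss over the first-order rate, 0.326 in grey, and it grows in proportion to the starting substrate.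

In her view, with x the fraction of substrate remaining, the share passing by the first-order path is 1/(1 + Λx). At the start end, x = 1, that is 1/(1 + Λ), and at the far end, with little substrate left, it nears 1. Averaged over the run, the two ends join to φ = ln(1 + Λ)/Λ, which is 0.866 at 0.30 M. At 1.2 M, Λ becomes 1.30 and φ becomes 0.640.

I side with Vera. Refitting the plateaus with φ gives c = 0.500 and K = 0.989 M. So I expect beta at 30.4 %, below Tom's figure, and alpha at 20.8 %. For eta and gamma the runs show nothing of temperature.

The forecast leans Tom's way with figures of its own: gamma > beta > eta > alpha at 6.0 min, beta > gamma > alpha > eta at 40 s, 44 % on top and 21 % last, since “Fourfold concentration should therefore favour target”.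

The flasks give beta > gamma > eta > alpha at 6.0 min and beta > alpha > gamma > eta at 40 s, with beta at 32.0 %, gamma at 26.9 %, eta at 24.4 % and alpha at 20.4 %.

    intermediate → solvolysis product (k = 13.0 s⁻¹, Ea = 69.0 kJ mol⁻¹)
    second nucleophile + intermediate → other capture product (k = 4.10 L mol⁻¹ s⁻¹, Ea = 39.0 kJ mol⁻¹)
    substrate → intermediate (k = 0.0710 s⁻¹, Ea = 100 kJ mol⁻¹)
    first nucleophile + intermediate → target (k = 13.0 L mol⁻¹ s⁻¹, Ea = 41.0 kJ mol⁻¹)
    2 substrate → homo dimer (k = 0.0330 L mol⁻¹ s⁻¹, Ea = 58.0 kJ mol⁻¹)
    (constants at 70 °C)

In beta at 0.123 min, substrate goes to the intermediate 2.2 times as fast as into homo dimer, a contest Tom's view does not hold. Beta ends with 32.8 % of its substrate in homo dimer, against 11.8 % in alpha, the flask with the least homo dimer and so the region where his view comes closest. The first nucleophile does not enter Λ, so a neighbour of beta charged with 2.00 equiv of first nucleophile keeps Λ = 1.30 and φ = 0.640, and reckons to 38.5 %. That neighbour holds 32.8 % homo dimer and 41.0 % target.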